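## The problem

Compound 16 is a trans-α,β-dibenzyl-γ-butyrolactone lignan. Its only non-aromatic ring, lactone ring C (O, C9, C8, C8', C9'), is fused to nothing. Ring A (3,4-dimethoxyphenyl) hangs on the α-carbon C8 through C7, and ring B (3,4-dihydroxyphenyl) hangs on the β-carbon C8' through C7'. The carbon chain is therefore easy to assemble. The real tasks are the two neighbouring stereocentres, 8R and 8'R, and the distinction between two arenes that differ only in O-methylation. C8 lies α to the lactone carbonyl, can be epimerised and prefers the trans arrangement, so C8' can dictate C8 by equilibration; C8' itself has no acidifying neighbour and must be installed in the absolute sense once and for all. The catechol of ring B is oxidised by air and base and binds metals, so it stays masked until the last step by groups that leave without touching the methyl ethers of ring A, and the lactone rules out hydride reagents, hard nucleophiles and aqueous base late in the route. The feature that opens the route is the substitution of C8': besides H and C8 it carries two CH2 arms, C9' on the lactone oxygen and C7' on ring B, and if C7' is traced back to a CH2–O group the two arms can be tied through one oxygen into a 3-substituted oxetane in which they are enantiotopic. With two identical ester groups on C8, the precursor 6 has a mirror plane, and a chiral acid can decide which CH2 becomes C9' in the same event that closes ring C.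

## Retrosynthesis

**16 ⇒ 15.** The two phenolic O–H bonds of ring B are traced back to O–benzyl bonds. Benzyl ethers differ from the methyl ethers of ring A in that they leave under neutral hydrogenolysis. This is the gentlest way to release an oxidation-prone catechol next to a lactone. The forward step only has to spare C7 and C7', which carry no heteroatom.

**15 ⇒ 12, through 14 and 13.** A tert-butoxycarbonyl group is placed on C8, so the forward step breaks C8–CO2. This looks like added complexity, but it removes a stereochemical task. C8 of 15 is reset by decarboxylation (13 to 14) and base equilibration (14 to 15) under the control of C8', so the configuration of the quaternary C8 in 12 is irrelevant. The extra ester also blocks enolisation of the lactone during the steps before it. The forward step must cleave the ester without harming the benzyl ethers and must end at the trans isomer.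

**12 ⇒ 9 + 11.** The bond between C7' and C1' of ring B is cut.
- The neighbouring cut, C8'–C7', would call for a benzyl nucleophile and an enantiopure butenolide.
- A C8–C8' cut would need an auxiliary on one half.
- The C7'–aryl cut turns ring B into the simple aryl bromide 11 and leaves C7' as a functionalised CH2. This uncovers the pair of similar arms on C8'.
- The forward reaction is an sp3–sp2 coupling at a primary, β-branched carbon that tolerates a lactone and an ester.

**9 ⇒ 8.** The C7'–Br bond is exchanged for C7'–OH. This is a functional-group change only, but it must be neutral and fast, since the free alcohol of 8 sits near two acyl groups.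

**8 ⇒ 6, through 7.** The O–C9' bond of ring C is cut and C9' is reconnected to the oxygen on C7', which gives the oxetane. The lactone carbonyl returns to a tert-butyl ester.
- One ring and both stereocentres disappear, and 6 is achiral with a mirror plane through C7, C8, C8' and the oxetane oxygen.
- Cutting C9–O instead would lead to a 1,3-diol that cannot be stored next to two esters.
- The oxetane holds both arms in a masked, base-stable form.
- The forward reaction asks a chiral Brønsted acid to activate the oxetane, an ester carbonyl oxygen to open it, and cation 7 to shed its tert-butyl group so that the proton returns to the catalyst.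

**6 ⇒ 3 + 5, and 5 ⇒ 4.** The C8–C7 bond is cut. A malonate anion and a benzylic bromide are the natural partners, and introducing the benzyl group last uses the more reactive electrophile for the more hindered bond. Bromide 5 comes from the commercial alcohol 4 and is made fresh because it does not keep.

**3 ⇒ 1 + 2.** The C8–C8' bond is cut between the malonate carbon and C3 of the oxetane. Both pieces are commercial. The forward displacement is slow for a four-membered ring, but elimination, the usual competitor at a secondary halide, is closed because it would put a double bond into the small ring.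

**11 ⇒ 10.** Two O–benzyl bonds are cut. The forward step is a double etherification of the commercial bromocatechol 10.

## Roads not taken

**Alternative 1:** ring B is built rather than bought.
- *Cut:* it removes C1'–C2' and C5'–C6' of ring B. It leads back to the propargyl lactone (3R,4R)-3-(3,4-dimethoxybenzyl)-4-(prop-2-yn-1-yl)dihydrofuran-2(3H)-one A1 and the symmetrical diene 2,3-bis(trimethylsilyloxy)buta-1,3-diene A2.
- *Forward key step:* CoBr2(dppe), reduced by zinc powder with ZnI2 present, would join the terminal alkyne of A1 with A2 in a formal [4+2] cycloaddition. The product is the 1,4-cyclohexadiene A3, which dehydrogenation and desilylation would carry to 16.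
- *Merits:* the symmetry of A2 removes any regiochemical question. The catechol arrives already masked by groups that fall off on work-up. No coupling at a hindered sp3 carbon and no hydrogenolysis are needed. In these respects it is better than the chosen plan.
- *Weak points:* the key step creates none of the stereochemistry, so both centres of A1 still need a separate asymmetric synthesis. It spends the main effort on the one part of the molecule that can be purchased. A2 and A3 are bis(silyl enol ethers) exposed to a zinc Lewis acid. The dehydrogenation of A3 needs an oxidant that stops at the catechol level and also spares the electron-rich benzylic C7.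
- *Comparison:* the chosen plan answers with a key step that solves the only hard problem, the absolute configuration at C8', and takes ring B from the shelf.

**Alternative 2:** a bond C8–C7' is first added to the target, and the resulting cyclopropane is then cut at C8–C8' and C8–C7'.
- *Cut:* it leads back to the diazoester (E)-3-[3,4-bis(benzyloxy)phenyl]allyl 2-diazo-3-(3,4-dimethoxyphenyl)propanoate A4.
- *Forward key step:* the Rh2(MEPY)4 antipode that leads to the (1S,5R,6S) product would generate the carbene at C8 and add it across the cinnamyl alkene to give the cyclopropane-fused lactone A5. Reductive opening of the push–pull bond C8–C7' and debenzylation could then take place in a single hydrogenation to 16.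
- *Merits:* this is the most compact road on paper, with two C–C bonds, two rings and three stereocentres in one step and a single step after it. In step count it beats the chosen plan.
- *Weak points:* all lie in A4.
  - The carbene carbon bears a CH2 with two benzylic hydrogens, so a 1,2-hydride shift to the unsaturated ester competes with cyclopropanation.
  - Dirhodium carboxamidates show their best selectivities with unsubstituted diazoacetates, and a trans-cinnamyl alkene is not their best partner.
  - The electron-rich rings and the benzylic OCH2 groups offer further sites for the carbene.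
  - The diazo compound has to be made and handled.
- *Comparison:* the key step of the chosen plan is less tested than carbene cyclopropanation as a class. However, its substrate 6 has no comparable built-in escape path, and enantiotopic-group selection is the only selectivity that has to survive to 16.

**Alternative 3:** C9' is removed as a one-carbon unit.
- *Cut:* C8'–C9' and C9–O are cut. This leads to the γ-keto ester methyl (2R)-4-[3,4-bis(benzyloxy)phenyl]-2-(3,4-dimethoxybenzyl)-4-oxobutanoate A6 and formaldehyde A7.
- *Forward key step:* with K2CO3 the ketone enolate at C8' of A6 would add to A7, and the new alkoxide would close ring C on the methyl ester to give the trans aroyl lactone A8. Hydrogenolytic removal of the electron-rich aryl ketone could be merged with debenzylation.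
- *Merits:* the operations are old and robust, the C1 unit costs nothing, and C8' settles trans by equilibration because it is α to the ketone. In the reliability of its single steps this road is ahead of the chosen plan.
- *Weak points:*
  - C8 of A6 must be set beforehand, most likely with a stoichiometric auxiliary or a separate asymmetric hydrogenation.
  - During the basic step the whole absolute information rests on that one centre, which is itself α to a carbonyl, while its neighbour is being equilibrated.
  - C8' of A8 keeps an acidic hydrogen, so a second addition of A7 and dehydration of the aldol before ring closure have to be held back.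
- *Comparison:* the chosen plan offers a catalytic source of chirality, a stereocentre that cannot epimerise once made, and an achiral precursor reached in three simple steps.

Key step: step 4

Assumption: the enantiomer of the acid that gives the C8' configuration drawn is fixed in a first screen (both are equally available). Compounds 7, 8, 9, 12 and 13 are drawn as the C8 epimer with the benzyl group trans to the C7' arm, and the other epimer is carried along because C8 is reset in step 8.

## Steps

Step 1
Reactants: 1 di-tert-butyl malonate; 2 3-iodooxetane
Product: 3 di-tert-butyl 2-(oxetan-3-yl)malonate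
Conditions: NaH, DMF, 0 °C; then 2, 80 °C
Reagents that add atoms: none
Why: Malonic ester alkylation by SN2 displacement at C3 of the oxetane forms C8–C8'. Elimination is closed because it would place a double bond in the four-membered ring, so heating can be used, and unactivated oxetanes are inert to stabilised carbanions.

Step 2
Reactants: 4 veratryl alcohol (3,4-dimethoxybenzyl alcohol)
Product: 5 3,4-dimethoxybenzyl bromide
Conditions: PBr3, Et2O, 0 °C; used at once
Reagents that add atoms: phosphorus tribromide, BrP(Br)Br
Why: This is the standard conversion of a benzylic alcohol into the bromide through its phosphite ester. The electron-rich bromide is labile, so it is taken into step 3 without storage.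

Step 3
Reactants: 3 di-tert-butyl 2-(oxetan-3-yl)malonate; 5 3,4-dimethoxybenzyl bromide
Product: 6 di-tert-butyl 2-(3,4-dimethoxybenzyl)-2-(oxetan-3-yl)malonate
Conditions: NaH, DMF, 0 °C; then 5, 0 °C to rt
Reagents that add atoms: none
Why: A second malonate alkylation forms C8–C7, and the hindered anion is matched with a very reactive benzylic bromide. The product is achiral with a mirror plane, so no stereochemical question arises.

Step 4
Reactants: 6 di-tert-butyl 2-(3,4-dimethoxybenzyl)-2-(oxetan-3-yl)malonate
Product: 8 tert-butyl (3S,4S)-3-(3,4-dimethoxybenzyl)-4-(hydroxymethyl)-2-oxotetrahydrofuran-3-carboxylate, via dialkoxycarbenium ion 7 (not isolated)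
Conditions: 3,3'-bis(2,4,6-triisopropylphenyl)-1,1'-binaphthyl-2,2'-diyl hydrogen phosphate (10 mol%, enantiomer giving the (4S) lactone), 4 Å MS, toluene, 40 °C
Reagents that add atoms: none
Why: Proposed new method: the phosphoric acid hydrogen-bonds to the oxetane oxygen of 6 and weakens both C–O bonds, the carbonyl oxygen of one tert-butyl ester attacks one oxetane CH2 from the rear to form O–C9' and cation 7 as its chiral phosphate ion pair, and 7 loses isobutene, returns the proton to the catalyst and leaves lactone 8 with C7' freed as CH2OH. The closest known reaction types are the chiral-phosphoric-acid-catalysed intramolecular desymmetrising opening of 3-substituted oxetanes by tethered alcohols and the acid-induced dealkylative cyclisation of tert-butyl esters and carbamates onto strained cyclic ethers; the new element is the pairing of the weak ester nucleophile with a chiral acid. Ring C closes in the 5-exo-tet mode. C8' is set by the catalyst alone, because the two oxetane CH2 groups of 6 are enantiotopic and only the pocket formed by the 2,4,6-triisopropylphenyl groups can tell them apart. C8 is set by which of the two enantiotopic esters attacks, expected to be the one that leaves the benzyl group trans to the departing arm, and this centre is erased in step 8. The step needs chemoselectivity for ester oxygen over ring A (a 6-exo Friedel–Crafts opening) and over water, which the shorter 5-exo path, the gem-dialkyl effect at C8, the two equivalent ester groups and the sieves should secure. The run is stopped at full conversion and 8 is used at once, since prolonged acid contact would let the free alcohol attack the second ester or the lactone carbonyl.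

Step 5
Reactants: 8 tert-butyl (3S,4S)-3-(3,4-dimethoxybenzyl)-4-(hydroxymethyl)-2-oxotetrahydrofuran-3-carboxylate
Product: 9 tert-butyl (3S,4R)-4-(bromomethyl)-3-(3,4-dimethoxybenzyl)-2-oxotetrahydrofuran-3-carboxylate
Conditions: CBr4, PPh3, CH2Cl2, 0 °C
Reagents that add atoms: carbon tetrabromide, BrC(Br)(Br)Br
Why: The Appel reaction works under neutral conditions with displacement at the primary C7', so C8' is untouched (its descriptor changes only through priorities). Removing the hydroxyl group quickly ends the risk of acyl migration between the two arms, and a bromide is chosen so that its reactivity matches that of aryl bromide 11 in step 7.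

Step 6
Reactants: 10 4-bromocatechol
Product: 11 1,2-bis(benzyloxy)-4-bromobenzene
Conditions: BnBr, K2CO3, DMF, 60 °C, N2
Reagents that add atoms: benzyl bromide, BrCc1ccccc1
Why: This is a double Williamson ether synthesis, run under inert gas so that the catecholate is not oxidised.

Step 7
Reactants: 9 tert-butyl (3S,4R)-4-(bromomethyl)-3-(3,4-dimethoxybenzyl)-2-oxotetrahydrofuran-3-carboxylate; 11 1,2-bis(benzyloxy)-4-bromobenzene
Product: 12 tert-butyl (3S,4R)-4-[3,4-bis(benzyloxy)benzyl]-3-(3,4-dimethoxybenzyl)-2-oxotetrahydrofuran-3-carboxylate
Conditions: NiI2 (10 mol%), 4,4'-dimethoxy-2,2'-bipyridine (10 mol%), NaI (25 mol%), pyridine (10 mol%), Zn, DMPU, 60 °C; 11 in excess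
Reagents that add atoms: none
Why: In this nickel-catalysed reductive cross-electrophile coupling of an aryl bromide with a primary alkyl bromide, zerovalent nickel inserts into the C–Br bond of 11, the C7' radical released from 9 is captured by the arylnickel species, reductive elimination forms C7'–C1', and zinc closes the cycle. The radical sits on C7', so C8' is not touched. The quaternary C8 prevents enolisation and hence internal displacement of bromide, and lactone, ester and benzyl ethers are tolerated by this reaction type.

Step 8
Reactants: 12 tert-butyl (3S,4R)-4-[3,4-bis(benzyloxy)benzyl]-3-(3,4-dimethoxybenzyl)-2-oxotetrahydrofuran-3-carboxylate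
Product: 15 (3R,4R)-4-[3,4-bis(benzyloxy)benzyl]-3-(3,4-dimethoxybenzyl)dihydrofuran-2(3H)-one, via carboxylic acid 13 (not isolated), via C8-epimeric lactone 14 (not isolated)
Conditions: CF3CO2H, CH2Cl2, 0 °C to rt; evaporate; toluene, 110 °C; then DBU (20 mol%), 50 °C
Reagents that add atoms: none
Why: Acidolysis of the tert-butyl ester gives the malonic-type acid 13, which decarboxylates on heating through the lactone enol to 14. Because kinetic protonation of that enol need not favour trans, catalytic DBU then equilibrates C8 to the more stable trans isomer under the control of C8', which has no acidic hydrogen and is not affected.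

Step 9
Reactants: 15 (3R,4R)-4-[3,4-bis(benzyloxy)benzyl]-3-(3,4-dimethoxybenzyl)dihydrofuran-2(3H)-one
Product: 16 (3R,4R)-4-(3,4-dihydroxybenzyl)-3-(3,4-dimethoxybenzyl)dihydrofuran-2(3H)-one
Conditions: H2 (1 atm), Pd/C (10 wt%), degassed EtOAc/EtOH, rt
Reagents that add atoms: none
Why: Catalytic hydrogenolysis of the aryl benzyl ethers under neutral conditions releases the catechol without base or oxidant. The methyl ethers, the lactone, C7, C7' and both stereocentres are not affected.

## Compound list

1 | di-tert-butyl malonate | CC(C)(C)OC(=O)CC(=O)OC(C)(C)C | starting material
2 | 3-iodooxetane | IC1COC1 | starting material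
3 | di-tert-butyl 2-(oxetan-3-yl)malonate | CC(C)(C)OC(=O)C(C1COC1)C(=O)OC(C)(C)C | intermediate
4 | veratryl alcohol | COc1ccc(CO)cc1OC | starting material
5 | 3,4-dimethoxybenzyl bromide | COc1ccc(CBr)cc1OC | intermediate
6 | di-tert-butyl 2-(3,4-dimethoxybenzyl)-2-(oxetan-3-yl)malonate | COc1ccc(CC(C2COC2)(C(=O)OC(C)(C)C)C(=O)OC(C)(C)C)cc1OC | intermediate
7 | 2-tert-butoxy-3-(tert-butoxycarbonyl)-3-(3,4-dimethoxybenzyl)-4-(hydroxymethyl)-4,5-dihydro-3H-furan-1-ium (dialkoxycarbenium ion, chiral phosphate as counter-ion) | COc1ccc(C[C@@]2(C(=O)OC(C)(C)C)C(=[O+]C(C)(C)C)OC[C@@H]2CO)cc1OC | intermediate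
8 | tert-butyl (3S,4S)-3-(3,4-dimethoxybenzyl)-4-(hydroxymethyl)-2-oxotetrahydrofuran-3-carboxylate | COc1ccc(C[C@@]2(C(=O)OC(C)(C)C)C(=O)OC[C@@H]2CO)cc1OC | intermediate
9 | tert-butyl (3S,4R)-4-(bromomethyl)-3-(3,4-dimethoxybenzyl)-2-oxotetrahydrofuran-3-carboxylate | COc1ccc(C[C@@]2(C(=O)OC(C)(C)C)C(=O)OC[C@@H]2CBr)cc1OC | intermediate
10 | 4-bromocatechol | Oc1ccc(Br)cc1O | starting material
11 | 1,2-bis(benzyloxy)-4-bromobenzene | Brc1ccc(OCc2ccccc2)c(OCc2ccccc2)c1 | intermediate
12 | tert-butyl (3S,4R)-4-[3,4-bis(benzyloxy)benzyl]-3-(3,4-dimethoxybenzyl)-2-oxotetrahydrofuran-3-carboxylate | COc1ccc(C[C@@]2(C(=O)OC(C)(C)C)C(=O)OC[C@@H]2Cc2ccc(OCc3ccccc3)c(OCc3ccccc3)c2)cc1OC | intermediate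
13 | (3R,4R)-4-[3,4-bis(benzyloxy)benzyl]-3-(3,4-dimethoxybenzyl)-2-oxotetrahydrofuran-3-carboxylic acid | COc1ccc(C[C@@]2(C(=O)O)C(=O)OC[C@@H]2Cc2ccc(OCc3ccccc3)c(OCc3ccccc3)c2)cc1OC | intermediate
14 | (4R)-4-[3,4-bis(benzyloxy)benzyl]-3-(3,4-dimethoxybenzyl)dihydrofuran-2(3H)-one, mixture of epimers at C3 (C8) | COc1ccc(CC2C(=O)OC[C@@H]2Cc2ccc(OCc3ccccc3)c(OCc3ccccc3)c2)cc1OC | intermediate
15 | (3R,4R)-4-[3,4-bis(benzyloxy)benzyl]-3-(3,4-dimethoxybenzyl)dihydrofuran-2(3H)-one | COc1ccc(C[C@H]2C(=O)OC[C@@H]2Cc2ccc(OCc3ccccc3)c(OCc3ccccc3)c2)cc1OC | intermediate
16 | (3R,4R)-4-(3,4-dihydroxybenzyl)-3-(3,4-dimethoxybenzyl)dihydrofuran-2(3H)-one | COc1ccc(C[C@H]2C(=O)OC[C@@H]2Cc2ccc(O)c(O)c2)cc1OC | target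

## Step count and risks

Total step count: 9. Longest linear sequence: 7 (steps 1, 3, 4, 5, 7, 8, 9).

**Step 4 (key step).**
- *What may go wrong:* the most likely failure is sluggish turnover. An ester carbonyl is a far weaker nucleophile than the alcohols used in the known openings, and the heating needed to compensate would loosen the ion pair and lower the discrimination between the two CH2 groups.
- *Second danger:* the liberated alcohol may react further under acid catalysis. Lactonisation onto the remaining ester on the same face would restore a mirror plane and waste material. Migration of the lactone acyl group to the free arm would exchange C9' and C7' and erode the enantiomeric purity.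
- *Minor path:* Friedel–Crafts opening of the oxetane by ring A.
- *Fallback:* it sets out from 6 and comes back at 9, so it also replaces step 5.
  - It uses the known enantioselective intermolecular opening of 3-substituted oxetanes by bromotrimethylsilane under a chiral squaramide hydrogen-bond donor.
  - The donor is of the type 3-{[3,5-bis(trifluoromethyl)phenyl]amino}-4-({3,3-dimethyl-1-oxo-1-[2-(phenanthren-9-yl)pyrrolidin-1-yl]butan-2-yl}amino)cyclobut-3-ene-1,2-dione (the *unlike* diastereomer), with the enantiomer chosen as needed.
  - This should give di-tert-butyl 2-[(2R)-1-bromo-3-(trimethylsilyloxy)propan-2-yl]-2-(3,4-dimethoxybenzyl)malonate F1.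
  - Methanolysis of the silyl ether with a trace of acid gives di-tert-butyl 2-[(2R)-1-bromo-3-hydroxypropan-2-yl]-2-(3,4-dimethoxybenzyl)malonate F2.
  - The known Brønsted-acid-catalysed lactonisation of γ-hydroxy di-tert-butyl malonates (diphenyl hydrogen phosphate, toluene) then closes ring C onto either ester to give 9.
  - In this variant bromide selects the enantiotopic CH2, the oxetane oxygen stays on C9', and no free alcohol is left beside a spare ester after ring closure.

**Step 1.**
- *What may go wrong:* displacement at a four-membered ring carbon is slow and the di-tert-butyl malonate anion is bulky. Incomplete conversion and slow thermal loss of the tert-butyl esters on long heating are the likely problems.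
- *Fallback:* it gives up the displacement and builds C8–C8' by olefination. It uses neither 1 nor 2 and so sets out from no numbered compound of the route. It starts from purchased oxetan-3-one F3 and comes back at 3.
  - Wittig olefination of F3 with tert-butyl (triphenylphosphoranylidene)acetate gives tert-butyl 2-(oxetan-3-ylidene)acetate F4.
  - Hydrogenation over Pd/C gives tert-butyl 2-(oxetan-3-yl)acetate F5.
  - C-acylation of the lithium enolate of F5 (two equivalents of lithium diisopropylamide, THF, −78 °C) with di-tert-butyl dicarbonate gives 3.

**Step 7.**
- *What may go wrong:* the electron-rich aryl bromide adds slowly to zerovalent nickel, so the valuable alkyl bromide may be consumed by homocoupling or hydrodehalogenation before it is captured. The zinc salts formed at 60 °C may also assist displacement of bromide by the ester carbonyl on the same face, with loss of the tert-butyl group.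
- *Fallback:* it separates the two activations and replaces the radical cross-electrophile process by a palladium-catalysed coupling of a preformed organometallic. It sets out from 8 and comes back at 12.
  - Iodination (I2, PPh3, imidazole) gives tert-butyl (3S,4R)-3-(3,4-dimethoxybenzyl)-4-(iodomethyl)-2-oxotetrahydrofuran-3-carboxylate F6.
  - Zinc insertion (Zn dust, LiCl, THF, 25–40 °C) gives {[(3R,4S)-4-(tert-butoxycarbonyl)-4-(3,4-dimethoxybenzyl)-5-oxotetrahydrofuran-3-yl]methyl}zinc iodide F7.
  - Negishi coupling with 11 (Pd(OAc)2, 2-dicyclohexylphosphino-2',6'-dimethoxybiphenyl, THF) gives 12.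

**Step 8.**
- *What may go wrong:* the acidolysis generates a tert-butyl cation beside three electron-rich rings. Ring alkylation and partial acid-induced loss or migration of benzyl groups are the likely side processes, and incomplete equilibration at C8 would leave cis material.
- *Fallback:* it avoids free cations altogether. It sets out from 12 and comes back at 15. Neutral thermolysis of 12 in diphenyl ether at about 200 °C removes the tert-butyl group by a concerted retro-ene elimination. Acid 13 decarboxylates at once at that temperature to 14, and the same DBU equilibration follows. No new compound is made.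

## Further compounds

F1 | step 4 | di-tert-butyl 2-[(2R)-1-bromo-3-(trimethylsilyloxy)propan-2-yl]-2-(3,4-dimethoxybenzyl)malonate | COc1ccc(CC(C(=O)OC(C)(C)C)(C(=O)OC(C)(C)C)[C@@H](CBr)CO[Si](C)(C)C)cc1OC
F2 | step 4 | di-tert-butyl 2-[(2R)-1-bromo-3-hydroxypropan-2-yl]-2-(3,4-dimethoxybenzyl)malonate | COc1ccc(CC(C(=O)OC(C)(C)C)(C(=O)OC(C)(C)C)[C@@H](CBr)CO)cc1OC
F3 | step 1 | oxetan-3-one (purchased) | O=C1COC1
F4 | step 1 | tert-butyl 2-(oxetan-3-ylidene)acetate | CC(C)(C)OC(=O)C=C1COC1
F5 | step 1 | tert-butyl 2-(oxetan-3-yl)acetate | CC(C)(C)OC(=O)CC1COC1
F6 | step 7 | tert-butyl (3S,4R)-3-(3,4-dimethoxybenzyl)-4-(iodomethyl)-2-oxotetrahydrofuran-3-carboxylate | COc1ccc(C[C@@]2(C(=O)OC(C)(C)C)C(=O)OC[C@@H]2CI)cc1OC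
F7 | step 7 | {[(3R,4S)-4-(tert-butoxycarbonyl)-4-(3,4-dimethoxybenzyl)-5-oxotetrahydrofuran-3-yl]methyl}zinc iodide | COc1ccc(C[C@@]2(C(=O)OC(C)(C)C)C(=O)OC[C@@H]2C[Zn]I)cc1OC
F0 | step 8 | none | none
A1 | alternative 1 | (3R,4R)-3-(3,4-dimethoxybenzyl)-4-(prop-2-yn-1-yl)dihydrofuran-2(3H)-one | COc1ccc(C[C@H]2C(=O)OC[C@@H]2CC#C)cc1OC
A2 | alternative 1 | 2,3-bis(trimethylsilyloxy)buta-1,3-diene | C=C(O[Si](C)(C)C)C(=C)O[Si](C)(C)C
A3 | alternative 1 | (3R,4R)-4-{[4,5-bis(trimethylsilyloxy)cyclohexa-1,4-dien-1-yl]methyl}-3-(3,4-dimethoxybenzyl)dihydrofuran-2(3H)-one | COc1ccc(C[C@H]2C(=O)OC[C@@H]2CC2=CCC(O[Si](C)(C)C)=C(O[Si](C)(C)C)C2)cc1OC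
A4 | alternative 2 | (E)-3-[3,4-bis(benzyloxy)phenyl]allyl 2-diazo-3-(3,4-dimethoxyphenyl)propanoate | COc1ccc(CC(=[N+]=[N-])C(=O)OC/C=C/c2ccc(OCc3ccccc3)c(OCc3ccccc3)c2)cc1OC
A5 | alternative 2 | (1S,5R,6S)-6-[3,4-bis(benzyloxy)phenyl]-1-(3,4-dimethoxybenzyl)-3-oxabicyclo[3.1.0]hexan-2-one (exo aryl) | O=C1OC[C@@H]2[C@@H](c3ccc(OCc4ccccc4)c(OCc4ccccc4)c3)[C@]12Cc1ccc(OC)c(OC)c1
A6 | alternative 3 | methyl (2R)-4-[3,4-bis(benzyloxy)phenyl]-2-(3,4-dimethoxybenzyl)-4-oxobutanoate | COc1ccc(C[C@H](CC(=O)c2ccc(OCc3ccccc3)c(OCc3ccccc3)c2)C(=O)OC)cc1OC
A7 | alternative 3 | formaldehyde | C=O
A8 | alternative 3 | (3R,4R)-4-[3,4-bis(benzyloxy)benzoyl]-3-(3,4-dimethoxybenzyl)dihydrofuran-2(3H)-one | COc1ccc(C[C@H]2C(=O)OC[C@@H]2C(=O)c2ccc(OCc3ccccc3)c(OCc3ccccc3)c2)cc1OC
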